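**Assumption:** 2'-hydroxy-3',4'-dimethoxyacetophenone is taken as a purchasable catalogue compound, so all five methoxy groups are bought with the two starting materials.

## Retrosynthetic overview

- Target (2S)-flavan ⇒ (2S)-flavanone, by removing the C4 carbonyl oxygen (C=O → CH–OH → CH2), the order of events presumed in the plant.
- (2S)-Flavanone ⇒ 2'-hydroxychalcone, by opening O1–C2. Forward, this is a catalytic enantioselective 6-endo oxa-Michael closure (the chalcone isomerase reaction) run directly on the unactivated chalcone, with no activating ester or auxiliary. It forms the only new ring and the only stereocentre in one step.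
- 2'-Hydroxychalcone ⇒ 2'-hydroxy-3',4'-dimethoxyacetophenone + 3,4,5-trimethoxybenzaldehyde (Claisen–Schmidt).
- Ring order: rings A and B are bought as arenes; the pyran ring C is closed in step 2; no ring is formed afterwards.

## Route

Step 1
Reactants: 1 2'-hydroxy-3',4'-dimethoxyacetophenone; 2 3,4,5-trimethoxybenzaldehyde
Product: 3 (E)-2'-hydroxy-3',4',3,4,5-pentamethoxychalcone
Conditions: KOH (5 equiv, 50% aq), EtOH, 0 °C → rt, 36 h; pour onto ice/2 M HCl (pH 3); filter, recrystallise (EtOH)
Reagents that add atoms: none
Why: Claisen–Schmidt (crossed aldol) condensation in which the aldehyde cannot enolise, the methyl ketone is the only enolisable partner and E1cB dehydration gives only the conjugated (E)-enone; no stereocentre is formed.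

Step 2
Reactants: 3 (E)-2'-hydroxy-3',4',3,4,5-pentamethoxychalcone
Product: 4 (2S)-7,8-dimethoxy-2-(3,4,5-trimethoxyphenyl)chroman-4-one
Conditions: epi-9-amino-9-deoxyquinidine N'-[3,5-bis(trifluoromethyl)phenyl]thiourea (10 mol%), PhMe (0.1 M), 30 °C, 2–4 d, chiral-HPLC monitoring, stopped when the ee of 4 starts to fall; SiO2 (recover 3), recrystallise 4 (EtOH) to raise ee
Reagents that add atoms: none
Why: Bifunctional-organocatalytic asymmetric intramolecular oxa-Michael addition (6-endo-trig, the chalcone isomerase reaction): the thiourea hydrogen-bonds the enone carbonyl while the quinuclidine nitrogen deprotonates the 2'-OH, so the catalyst-bound phenoxide adds to the Si face of C-β and C2 is formed as 2S under catalyst control, the run being stopped before equilibrium so that retro-Michael racemisation does not erode the ee.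

Step 3
Reactants: 4 (2S)-7,8-dimethoxy-2-(3,4,5-trimethoxyphenyl)chroman-4-one
Product: 6 (2S)-7,8,3',4',5'-pentamethoxyflavan, via cis-flavan-4-ol 5 (not isolated)
Conditions: NaBH4 (1.5 equiv), THF/MeOH 4:1, 0 °C, 1 h; evaporate in the same flask; then CH2Cl2 (0.05 M), Et3SiH (5 equiv), TFA (10 equiv, added last), −20 → 0 °C, 1 h; aq NaHCO3
Reagents that add atoms: none
Why: Carbonyl 1,2-reduction followed by ionic hydrogenation, in which borohydride gives the 2,4-cis carbinol, TFA ionises C4–OH to a benzylic cation stabilised by O1 and the 7-OMe group and Et3SiH traps it as CH2, so that C2 is never touched (its retro-Michael pathway is closed once C4 is sp3), 2S is carried through and the transient C4 centre is erased.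

## Compound list

1 | 2'-hydroxy-3',4'-dimethoxyacetophenone [1-(2-hydroxy-3,4-dimethoxyphenyl)ethanone] | CC(=O)c1ccc(OC)c(OC)c1O | starting material
2 | 3,4,5-trimethoxybenzaldehyde | COc1cc(C=O)cc(OC)c1OC | starting material
3 | (E)-1-(2-hydroxy-3,4-dimethoxyphenyl)-3-(3,4,5-trimethoxyphenyl)prop-2-en-1-one | COc1cc(/C=C/C(=O)c2ccc(OC)c(OC)c2O)cc(OC)c1OC | intermediate
4 | (2S)-7,8-dimethoxy-2-(3,4,5-trimethoxyphenyl)chroman-4-one | COc1cc([C@@H]2CC(=O)c3ccc(OC)c(OC)c3O2)cc(OC)c1OC | intermediate
5 | (2S,4S)-7,8-dimethoxy-2-(3,4,5-trimethoxyphenyl)chroman-4-ol (2,4-cis) | COc1cc([C@@H]2C[C@H](O)c3ccc(OC)c(OC)c3O2)cc(OC)c1OC | intermediate (not isolated)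
6 | (2S)-7,8-dimethoxy-2-(3,4,5-trimethoxyphenyl)chromane [(2S)-7,8,3',4',5'-pentamethoxyflavan] | COc1cc([C@@H]2CCc3ccc(OC)c(OC)c3O2)cc(OC)c1OC | target

## Totals and risks

Total step count: 3. Longest linear sequence: 3 (1 → 3 → 4 → 6; 2 enters in step 1).

**Step 2 (highest risk).** The enone is electron-rich and the phenol is hydrogen-bonded, so the closure is slow, and it is reversible, so ee can be moderate and falls with time. The facial sense for this tethered addition is not predicted with certainty and must be confirmed on the first run by CD of 4 ((2S)-flavanones show a positive Cotton effect near 330 nm and a negative one near 290 nm). If the quinidine-derived catalyst gives 2R, the quinine-derived pseudo-enantiomer replaces it; this changes the catalogue catalyst, not the route.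

The fallback sets out from 3 and returns at 5. It moves the stereo-discrimination from the ring closure to the carbonyl reduction. Cyclise 3 without stereocontrol (NaOAc, EtOH, reflux) to the racemic flavanone F1. Subject it to asymmetric transfer hydrogenation with RuCl[(S,S)-TsDPEN](p-cymene) (1 mol%), HCO2H/Et3N 5:2, EtOAc, rt, stopped near 50% conversion. This is a kinetic resolution: the (S,S) catalyst sets 4S and should react much faster with the 2S enantiomer, where hydride delivery gives the all-equatorial cis product (the match is to be confirmed on the first run). The product is the (2S,4S)-flavan-4-ol 5 (at most 50% per pass). The unreacted (2R)-flavanone F2 is separated, racemised with base through ring opening to 3 and reclosure, and recycled. Compound 5 then enters the Et3SiH/TFA stage of step 3 unchanged.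

**Step 3.** The C4 cation can alkylate the electron-rich rings of a second molecule (dimers), lose a proton to a flav-3-ene that disproportionates, or, on long acid exposure, put C2 at risk.

The fallback sets out from 5, now isolated after the borohydride stage by aqueous work-up, and returns at 6. It replaces the cation by a radical. Treat 5 with 1,1'-thiocarbonyldiimidazole (DMAP cat., ClCH2CH2Cl, 60 °C) to give the O-thiocarbonylimidazolide F3. Reduce this with Bu3SnH/AIBN in toluene at 85 °C (Barton–McCombie deoxygenation) to 6. The C4 benzylic radical has no pathway to open the ring or reach C2.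

**Step 1.** The phenoxide of 1 is a reluctant enolate precursor, and under strong base part of 3 can close to racemic flavanone, which would contaminate step 2.

The fallback sets out from 1 and returns at 3. It masks the phenol. Convert 1 with MOMCl/iPr2NEt in CH2Cl2 (NaH/DMF if the hydrogen-bonded OH is sluggish) to the MOM ether F4. Condense this with 2 (Ba(OH)2·8H2O, MeOH, rt) to the MOM-protected chalcone F5; with no free phenol there is neither enolate deactivation nor ring closure. Brief treatment with 3 M HCl/MeOH at 40 °C then releases 3.

## Further compounds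

F1 | step 2 | rac-7,8-dimethoxy-2-(3,4,5-trimethoxyphenyl)chroman-4-one | COc1cc(C2CC(=O)c3ccc(OC)c(OC)c3O2)cc(OC)c1OC
F2 | step 2 | (2R)-7,8-dimethoxy-2-(3,4,5-trimethoxyphenyl)chroman-4-one (unreacted enantiomer of the resolution) | COc1cc([C@H]2CC(=O)c3ccc(OC)c(OC)c3O2)cc(OC)c1OC
F3 | step 3 | O-[(2S,4S)-7,8-dimethoxy-2-(3,4,5-trimethoxyphenyl)chroman-4-yl] 1H-imidazole-1-carbothioate | COc1cc([C@@H]2C[C@H](OC(=S)n4ccnc4)c3ccc(OC)c(OC)c3O2)cc(OC)c1OC
F4 | step 1 | 1-[3,4-dimethoxy-2-(methoxymethoxy)phenyl]ethanone | CC(=O)c1ccc(OC)c(OC)c1OCOC
F5 | step 1 | (E)-1-[3,4-dimethoxy-2-(methoxymethoxy)phenyl]-3-(3,4,5-trimethoxyphenyl)prop-2-en-1-one | COCOc1c(C(=O)/C=C/c2cc(OC)c(OC)c(OC)c2)ccc(OC)c1OC
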